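**Retrosynthetic overview**
- The target is a (3R)-5,7-dihydroxyisoflavanone whose ring B is 1,2,3,4-tetrasubstituted: C1' is bonded to C3, C2' carries OMe, C3' carries the CH=CH carbon of the dimethylpyran ring D and C4' carries the ring D oxygen. The strategy rests on this contiguous pattern.
- C3–C1' is cut last: an enantioconvergent nickel/pybox Negishi coupling joins a racemic 3-bromo-5,7-bis(silyloxy)chroman-4-one to a chromen-6-ylzinc iodide, and desilylation follows.
- Ring D is cut at C3'–CH, C4'–O and O–CMe2 in one operation: 4-bromo-3-methoxybenzyne plus 3-methylbut-2-enal ([2+2], benzoxete opening, oxa-6π). The OMe beside the triple bond fixes the orientation and Br at C1' is carried as the coupling handle.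
- The aryne precursor comes from 4-bromo-3-methoxyphenol by carbamate-directed silylation at the carbon between the two oxygens, then triflation. Rings A and C come from phloroglucinol and 3-chloropropanoic acid.
- Order of ring formation: ring D onto ring B (step 4), ring C onto ring A (step 6), then the two bicycles are joined (step 9).

Key step: step 4

Assumption: the sense of induction of the nickel/pybox catalyst on a cyclic bromoketone cannot be read from acyclic cases, so the ligand antipode that gives (3R) is to be fixed on a model coupling.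

Step 1
Reactants: 1 4-bromo-3-methoxyphenol
Product: 2 4-bromo-3-methoxyphenyl N-isopropylcarbamate
Conditions: i-PrNCO, Et3N (cat.), CH2Cl2, rt
Reagents that add atoms: isopropyl isocyanate, CC(C)N=C=O
Why: Amine-catalysed addition of the phenol O–H across the isocyanate (carbamoylation) installs a directing group that can later be removed under mild amine conditions.

Step 2
Reactants: 2 4-bromo-3-methoxyphenyl N-isopropylcarbamate
Product: 6 4-bromo-3-methoxy-2-(trimethylsilyl)phenyl N-isopropylcarbamate, via N-silyl carbamate 3 (not isolated), via aryllithium 4 (not isolated), via bis-silyl carbamate 5 (not isolated)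
Conditions: Me3SiOTf, TMEDA, Et2O, 0 °C → rt; then Me3SiCl, lithium 2,2,6,6-tetramethylpiperidide (LiTMP, 2.5 equiv), THF, −78 °C; aq NaHSO4 work-up
Reagents that add atoms: chlorotrimethylsilane, C[Si](C)(C)Cl
Why: Directed ortho-metalation: after N-silylation the C2–H between the carbamate and methoxy oxygens is the most acidic site, the hindered amide base removes it without bromine–lithium exchange, the aryllithium (which has no halogen ortho to it) is trapped in situ by Me3SiCl, and the N–Si bond is hydrolysed on work-up.

Step 3
Reactants: 6 4-bromo-3-methoxy-2-(trimethylsilyl)phenyl N-isopropylcarbamate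
Product: 8 4-bromo-3-methoxy-2-(trimethylsilyl)phenyl trifluoromethanesulfonate, via silylphenol 7 (not isolated)
Conditions: DBU, Et2NH, MeCN, 40 °C; then PhNTf2, rt
Reagents that add atoms: N-phenylbis(trifluoromethanesulfonimide), O=S(=O)(N(c1ccccc1)S(=O)(=O)C(F)(F)F)C(F)(F)F
Why: One-pot decarbamoylation–triflation: E1cB loss of isopropyl isocyanate (scavenged by Et2NH) frees the phenoxide, which is sulfonylated by PhNTf2 under conditions mild enough to keep the C–Si bond.

Step 4
Reactants: 8 4-bromo-3-methoxy-2-(trimethylsilyl)phenyl trifluoromethanesulfonate; 9 3-methylbut-2-enal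
Product: 13 6-bromo-5-methoxy-2,2-dimethyl-2H-chromene, via aryne 10 (not isolated), via benzoxete 11 (not isolated), via ortho-quinone methide 12 (not isolated)
Conditions: 9 (4 equiv), CsF (3 equiv), MeCN, rt → 50 °C, slow addition of 8
Reagents that add atoms: none
Why: Fluoride attacks silicon in 8 and triflate leaves to give aryne 10; the carbonyl oxygen of 9 adds to the aryne carbon meta to the methoxy group (the former C–OTf carbon, future C4'), the aryl anion developing at the carbon next to the methoxy group (future C3') closes on the carbonyl carbon, and benzoxete 11 opens by 4π retro-electrocyclisation to ortho-quinone methide 12. The closest known reaction type is the fluoride-induced formal [2+2] addition of arynes to aldehydes, which with α,β-unsaturated aldehydes is an established route to 2H-chromenes. The transient oxete ring forms by collapse of the aryl anion/oxocarbenium zwitterion, and ring D closes by a thermal disrotatory oxa-6π electrocyclisation of Z-configured 12 in which the dienone oxygen bonds to the CMe2 terminus; the E isomer can return through 11 until the Z isomer cyclises. No stereocentre is created, since C2 of ring D carries two methyl groups. The step needs regioselective addition across the triple bond and a 1:1 combination of the partners: the inductively withdrawing methoxy group beside the triple bond makes the distal carbon the electrophilic one and stabilises the anion at the proximal one, so oxygen goes to C4' and carbon to C3', while excess 9 and slow release of 10 should keep 12 from being intercepted by a second aryne. The C–Br bond and the methoxy group are spectators under CsF in MeCN.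

Step 5
Reactants: 14 phloroglucinol; 15 3-chloropropanoic acid
Product: 16 3-chloro-1-(2,4,6-trihydroxyphenyl)propan-1-one
Conditions: CF3SO3H, 80 °C
Reagents that add atoms: none
Why: Friedel–Crafts acylation of the symmetrical, highly activated triol by the acylium species formed in triflic acid can give only one mono-ketone, and the new carbonyl deactivates the ring against a second acylation.

Step 6
Reactants: 16 3-chloro-1-(2,4,6-trihydroxyphenyl)propan-1-one
Product: 17 5,7-dihydroxychroman-4-one
Conditions: 2 M aq NaOH, 0 °C → rt; then aq HCl to pH 2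
Reagents that add atoms: none
Why: Intramolecular Williamson etherification by an ortho phenoxide (6-exo-tet, or E1cB to the enone followed by oxa-Michael addition) closes ring C, and the two ortho hydroxyls are equivalent so a single product is expected.

Step 7
Reactants: 17 5,7-dihydroxychroman-4-one
Product: 18 5,7-bis(tert-butyldimethylsilyloxy)chroman-4-one
Conditions: TBSOTf (2.4 equiv), 2,6-lutidine, CH2Cl2, −78 → 0 °C
Reagents that add atoms: tert-butyldimethylsilyl trifluoromethanesulfonate, CC(C)(C)[Si](C)(C)OS(=O)(=O)C(F)(F)F
Why: O-silylation with the silyl triflate is forceful enough to cap the hydrogen-bonded 5-OH as well as the 7-OH, removing both acidic protons before the organometallic steps.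

Step 8
Reactants: 18 5,7-bis(tert-butyldimethylsilyloxy)chroman-4-one
Product: 20 rac-3-bromo-5,7-bis(tert-butyldimethylsilyloxy)chroman-4-one, via silyl enol ether 19 (not isolated)
Conditions: LiN(SiMe3)2, Me3SiCl, THF, −78 °C; then NBS, −78 → 0 °C
Reagents that add atoms: N-bromosuccinimide, O=C1CCC(=O)N1Br
Why: Kinetic enolisation with internal silyl trapping followed by electrophilic bromination of the silyl enol ether puts bromine at C3 at a temperature at which the silyloxy-substituted ring A should not be brominated.

Step 9
Reactants: 13 6-bromo-5-methoxy-2,2-dimethyl-2H-chromene; 20 rac-3-bromo-5,7-bis(tert-butyldimethylsilyloxy)chroman-4-one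
Product: 23 (3R)-5,7-bis(tert-butyldimethylsilyloxy)-3-(5-methoxy-2,2-dimethyl-2H-chromen-6-yl)chroman-4-one, via arylmagnesium bromide 21 (not isolated), via arylzinc iodide 22 (not isolated)
Conditions: 13, Mg, THF, 50 °C; ZnI2, THF, rt; then 20, NiCl2·glyme (5 mol %), (R,R)-Ph-pybox or its antipode (6.5 mol %), glyme/THF, −30 °C
Reagents that add atoms: none
Why: Proposed new method: arylzinc iodide 22 (from magnesium insertion into 13 and ZnI2 exchange) transmetalates to the nickel/pybox complex, the monovalent arylnickel species abstracts bromine from either enantiomer of 20 to give one planar C3 α-keto radical, this radical is captured by the chiral divalent arylnickel complex and the trivalent aryl(alkyl)nickel species reductively eliminates to form C3–C1', so the ligand alone sets the C3 configuration and the antipode giving (3R) is used; the closest known reaction type is the nickel/pybox enantioconvergent Negishi arylation of racemic acyclic α-bromo ketones with ArZnI at −30 °C, what is new is a cyclic 3-bromochroman-4-one with a β-aryloxy group and an arylzinc bearing an ortho methoxy group, and the base-free low-temperature conditions should leave the new tertiary α-aryl centre unepimerised.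

Step 10
Reactants: 23 (3R)-5,7-bis(tert-butyldimethylsilyloxy)-3-(5-methoxy-2,2-dimethyl-2H-chromen-6-yl)chroman-4-one
Product: 24 (3R)-5,7-dihydroxy-3-(5-methoxy-2,2-dimethyl-2H-chromen-6-yl)chroman-4-one
Conditions: HF·pyridine, pyridine, THF, 0 °C → rt
Reagents that add atoms: none
Why: Fluoride-mediated cleavage of the two aryl silyl ethers under buffered, weakly acidic conditions should free the phenols without enolising C3–H or protonating the ring D double bond, so the (3R) centre is retained.

**Compound list**
1 | 4-bromo-3-methoxyphenol | COc1cc(O)ccc1Br | starting material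
2 | 4-bromo-3-methoxyphenyl N-isopropylcarbamate | COc1cc(OC(=O)NC(C)C)ccc1Br | intermediate
3 | 4-bromo-3-methoxyphenyl N-isopropyl-N-(trimethylsilyl)carbamate | COc1cc(OC(=O)N(C(C)C)[Si](C)(C)C)ccc1Br | intermediate
4 | 4-bromo-2-lithio-3-methoxyphenyl N-isopropyl-N-(trimethylsilyl)carbamate | COc1c(Br)ccc(OC(=O)N(C(C)C)[Si](C)(C)C)c1[Li] | intermediate
5 | 4-bromo-3-methoxy-2-(trimethylsilyl)phenyl N-isopropyl-N-(trimethylsilyl)carbamate | COc1c(Br)ccc(OC(=O)N(C(C)C)[Si](C)(C)C)c1[Si](C)(C)C | intermediate
6 | 4-bromo-3-methoxy-2-(trimethylsilyl)phenyl N-isopropylcarbamate | COc1c(Br)ccc(OC(=O)NC(C)C)c1[Si](C)(C)C | intermediate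
7 | 4-bromo-3-methoxy-2-(trimethylsilyl)phenol | COc1c(Br)ccc(O)c1[Si](C)(C)C | intermediate
8 | 4-bromo-3-methoxy-2-(trimethylsilyl)phenyl trifluoromethanesulfonate | COc1c(Br)ccc(OS(=O)(=O)C(F)(F)F)c1[Si](C)(C)C | intermediate
9 | 3-methylbut-2-enal | CC(C)=CC=O | starting material
10 | 4-bromo-3-methoxy-1,2-didehydrobenzene (4-bromo-3-methoxybenzyne) | COC1=C(Br)C=CC#C1 | intermediate
11 | 4-bromo-3-methoxy-2-(2-methylprop-1-en-1-yl)-2H-benzo[b]oxete (racemic) | COc1c(Br)ccc2OC(C=C(C)C)c12 | intermediate
12 | (6Z)-4-bromo-5-methoxy-6-(3-methylbut-2-en-1-ylidene)cyclohexa-2,4-dien-1-one | COC1=C(Br)C=CC(=O)/C1=C\C=C(C)C | intermediate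
13 | 6-bromo-5-methoxy-2,2-dimethyl-2H-chromene | COc1c(Br)ccc2c1C=CC(C)(C)O2 | intermediate
14 | phloroglucinol | Oc1cc(O)cc(O)c1 | starting material
15 | 3-chloropropanoic acid | OC(=O)CCCl | starting material
16 | 3-chloro-1-(2,4,6-trihydroxyphenyl)propan-1-one | O=C(CCCl)c1c(O)cc(O)cc1O | intermediate
17 | 5,7-dihydroxychroman-4-one | O=C1CCOc2cc(O)cc(O)c12 | intermediate
18 | 5,7-bis(tert-butyldimethylsilyloxy)chroman-4-one | O=C1CCOc2cc(O[Si](C)(C)C(C)(C)C)cc(O[Si](C)(C)C(C)(C)C)c12 | intermediate
19 | 5,7-bis(tert-butyldimethylsilyloxy)-4-(trimethylsilyloxy)-2H-chromene | C[Si](C)(C)OC1=CCOc2cc(O[Si](C)(C)C(C)(C)C)cc(O[Si](C)(C)C(C)(C)C)c12 | intermediate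
20 | rac-3-bromo-5,7-bis(tert-butyldimethylsilyloxy)chroman-4-one | O=C1C(Br)COc2cc(O[Si](C)(C)C(C)(C)C)cc(O[Si](C)(C)C(C)(C)C)c12 | intermediate
21 | (5-methoxy-2,2-dimethyl-2H-chromen-6-yl)magnesium bromide | COc1c([Mg]Br)ccc2c1C=CC(C)(C)O2 | intermediate
22 | (5-methoxy-2,2-dimethyl-2H-chromen-6-yl)zinc iodide | COc1c([Zn]I)ccc2c1C=CC(C)(C)O2 | intermediate
23 | (3R)-5,7-bis(tert-butyldimethylsilyloxy)-3-(5-methoxy-2,2-dimethyl-2H-chromen-6-yl)chroman-4-one | COc1c([C@@H]2COc3cc(O[Si](C)(C)C(C)(C)C)cc(O[Si](C)(C)C(C)(C)C)c3C2=O)ccc2c1C=CC(C)(C)O2 | intermediate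
24 | (3R)-5,7-dihydroxy-3-(5-methoxy-2,2-dimethyl-2H-chromen-6-yl)chroman-4-one | COc1c([C@@H]2COc3cc(O)cc(O)c3C2=O)ccc2c1C=CC(C)(C)O2 | target

**Step count**
Total steps: 10. Longest linear sequence: 6 steps (steps 1, 2, 3, 4, 9, 10; the line through steps 5, 6, 7, 8, 9, 10 is equally long).

**Steps most likely to fail**

Step 9. Capture of the C3 radical by the ortho-methoxy arylnickel species may be slow, so that hydrodebromination or loss of HBr from 20 to the chromone competes. The ligand may also give poor facial selectivity on a cyclic ketone. The fallback uses known chemistry and sets out from 13 and 18. Palladium-catalysed ketone α-arylation (Pd2(dba)3, t-Bu3P·HBF4, NaOt-Bu, toluene, 70 °C) would give the racemic ketone rac-5,7-bis(tert-butyldimethylsilyloxy)-3-(5-methoxy-2,2-dimethyl-2H-chromen-6-yl)chroman-4-one F1. Noyori-type asymmetric transfer hydrogenation under dynamic kinetic resolution (RuCl(p-cymene)[(R,R)-TsDPEN], HCO2H/Et3N, EtOAc, 40 °C; catalyst antipode as the usual facial model predicts, to be confirmed) epimerises C3 through the enol while reducing the (3R) ketone faster. It should give the cis alcohol (3R,4R)-5,7-bis(tert-butyldimethylsilyloxy)-3-(5-methoxy-2,2-dimethyl-2H-chromen-6-yl)chroman-4-ol F2. Dess–Martin oxidation (NaHCO3, CH2Cl2, 0 °C) then comes back to the route at 23.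

Step 4. The ortho-quinone methide may be intercepted by a second aryne or by fluoride before it cyclises, the aryne may undergo an ene reaction with the allylic methyl groups of 9, or the orientation of addition may be incomplete. The fallback sets out from 2 and avoids the aryne. Lithiation exactly as in step 2 (through 3 and 4), but quenched with DMF and worked up with aqueous acid, would give 4-bromo-2-formyl-3-methoxyphenyl N-isopropylcarbamate F3. K2CO3 in MeOH removes the carbamate to give 3-bromo-6-hydroxy-2-methoxybenzaldehyde F4. Addition of 2-methylprop-1-enylmagnesium bromide (2.2 equiv, THF, 0 °C) gives 4-bromo-2-(1-hydroxy-3-methylbut-2-en-1-yl)-3-methoxyphenol F5. Warming with pyridinium p-toluenesulfonate in toluene dehydrates F5 to the same ortho-quinone methide 12, which closes to 13, where the route is rejoined.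

Step 8. Bromination of the electron-rich ring A or a second bromination at C3 may compete, and 20 may lose HBr to the chromone during purification. The fallback sets out from 19 and replaces electrophilic bromination by oxygenation and displacement. Rubottom oxidation (mCPBA, NaHCO3, CH2Cl2, −20 °C; then citric acid, MeOH) would give rac-5,7-bis(tert-butyldimethylsilyloxy)-3-hydroxychroman-4-one F6. An Appel reaction (CBr4, PPh3, CH2Cl2, 0 °C) converts F6 into 20, where the route is rejoined.

**Further compounds**
F1 | step 9 | rac-5,7-bis(tert-butyldimethylsilyloxy)-3-(5-methoxy-2,2-dimethyl-2H-chromen-6-yl)chroman-4-one | COc1c(C2COc3cc(O[Si](C)(C)C(C)(C)C)cc(O[Si](C)(C)C(C)(C)C)c3C2=O)ccc2c1C=CC(C)(C)O2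
F2 | step 9 | (3R,4R)-5,7-bis(tert-butyldimethylsilyloxy)-3-(5-methoxy-2,2-dimethyl-2H-chromen-6-yl)chroman-4-ol | COc1c([C@@H]2COc3cc(O[Si](C)(C)C(C)(C)C)cc(O[Si](C)(C)C(C)(C)C)c3[C@@H]2O)ccc2c1C=CC(C)(C)O2
F3 | step 4 | 4-bromo-2-formyl-3-methoxyphenyl N-isopropylcarbamate | COc1c(Br)ccc(OC(=O)NC(C)C)c1C=O
F4 | step 4 | 3-bromo-6-hydroxy-2-methoxybenzaldehyde | COc1c(Br)ccc(O)c1C=O
F5 | step 4 | 4-bromo-2-(1-hydroxy-3-methylbut-2-en-1-yl)-3-methoxyphenol (racemic) | COc1c(Br)ccc(O)c1C(O)C=C(C)C
F6 | step 8 | rac-5,7-bis(tert-butyldimethylsilyloxy)-3-hydroxychroman-4-one | O=C1C(O)COc2cc(O[Si](C)(C)C(C)(C)C)cc(O[Si](C)(C)C(C)(C)C)c12
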